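**Retrosynthetic overview**

1. The target is a linear pentaaryl tetraether (rings A–E) with thirteen free hydroxyls and no stereocentre; the last step is global O-demethylation of its tridecamethyl ether.
2. The C2–O–D1 ether is cut first: copper-catalysed O-arylation of an A–B–C phenol (hydroxyl on C2 of ring C, freed from a benzyl ether) with a D–E aryl bromide made by one Chan–Lam coupling.
3. Feature used: on ring B the ring A oxygen (B1) and the ring C oxygen (B5) are meta to each other, B2 and B6 carry hydrogen and B3/B4 carry oxygen. Ring B is therefore built between the two ether oxygens: B1–B2 from an aryl ethynyl ether carrying ring A, B3–B6 from a 3-aryloxy-4-methoxycyclobutenone carrying ring C. A Danheiser benzannulation forms B2–B3 and B1–B6 and leaves only the B3 hydroxyl free.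
4. The cyclobutenone comes from the ring C ynol ether and methoxyketene; both ynol ethers come from phenols through dichlorovinyl ethers. The ring C phenol, 2-(benzyloxy)-3,4,5-trimethoxyphenol, is made from 2,3,4-trimethoxybenzaldehyde by two Baeyer–Villiger oxidations around an ortho-formylation, which places the benzyl group on the correct oxygen.
5. Ring order: rings A, C, D and E are purchased arenes; a four-membered ring is made in step 7 and consumed in step 10, where ring B, the only ring built, is closed.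

Key step: step 10

Remark: the target is achiral. Ring atoms are numbered so that B1 carries the ring A oxygen, B5 the ring C oxygen, C1 the ring B oxygen, C2 the ring D oxygen, D1 the ring C oxygen and D4 the ring E oxygen. 2,4,6-Trimethoxyphenol, 4-bromo-2,6-dimethoxyphenol and 3,4,5-trimethoxyphenylboronic acid are taken as purchasable.

**Route**

Step 1
Reactants: 1 2,3,4-trimethoxybenzaldehyde
Product: 3 2,3,4-trimethoxyphenol, via aryl formate 2 (not isolated)
Conditions: mCPBA, CH2Cl2, 0 °C → rt; NaHCO3 wash; then K2CO3 (cat.), MeOH, rt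
Reagents that add atoms: mCPBA, OOC(=O)c1cccc(Cl)c1
Why: Baeyer–Villiger oxidation of a benzaldehyde with ortho and para alkoxy groups proceeds with aryl migration to the formate, which methanolysis cleaves to the phenol.

Step 2
Reactants: 3 2,3,4-trimethoxyphenol
Product: 4 2-hydroxy-3,4,5-trimethoxybenzaldehyde
Conditions: MgCl2, Et3N, (CH2O)n, MeCN, reflux; then 1 M HCl
Reagents that add atoms: paraformaldehyde (as formaldehyde), C=O
Why: The magnesium-mediated ortho-formylation of phenols (Casnati–Skattebøl reaction) delivers the formyl group only ortho to the hydroxyl through the magnesium phenoxide, and C6 of 3 is the single free ortho position.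

Step 3
Reactants: 4 2-hydroxy-3,4,5-trimethoxybenzaldehyde
Product: 5 2-(benzyloxy)-3,4,5-trimethoxybenzaldehyde
Conditions: BnBr, K2CO3, DMF, rt
Reagents that add atoms: benzyl bromide, BrCc1ccccc1
Why: Williamson etherification of the only phenol places the benzyl group on the oxygen that later becomes the ring D attachment point.

Step 4
Reactants: 5 2-(benzyloxy)-3,4,5-trimethoxybenzaldehyde
Product: 7 2-(benzyloxy)-3,4,5-trimethoxyphenol, via aryl formate 6 (not isolated)
Conditions: mCPBA, CH2Cl2, 0 °C → rt; NaHCO3 wash; then K2CO3 (cat.), MeOH, rt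
Reagents that add atoms: mCPBA, OOC(=O)c1cccc(Cl)c1
Why: A second Baeyer–Villiger oxidation with aryl migration (ortho benzyloxy and para methoxy donors) turns the formyl carbon into the free C1 hydroxyl next to the ring C–H, and benzyl and methyl ethers are inert to the peracid.

Step 5
Reactants: 7 2-(benzyloxy)-3,4,5-trimethoxyphenol
Product: 8 2-(benzyloxy)-1-{[(E)-1,2-dichloroethenyl]oxy}-3,4,5-trimethoxybenzene
Conditions: Cl2C=CHCl, K2CO3, DMF, 70 °C
Reagents that add atoms: trichloroethylene, ClC=C(Cl)Cl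
Why: Base-induced loss of HCl from trichloroethylene gives dichloroacetylene, to which the phenoxide adds in anti fashion (nucleophilic addition to a haloalkyne), so the (E)-1,2-dichlorovinyl ether should form.

Step 6
Reactants: 8 2-(benzyloxy)-1-{[(E)-1,2-dichloroethenyl]oxy}-3,4,5-trimethoxybenzene
Product: 11 2-(benzyloxy)-1-(ethynyloxy)-3,4,5-trimethoxybenzene, via chloroethynyl ether 9 (not isolated), via lithium acetylide 10 (not isolated)
Conditions: n-BuLi (2.5 equiv), THF, −78 → −40 °C; then H2O; used without storage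
Reagents that add atoms: none
Why: n-BuLi removes the vinylic proton and β-elimination of LiCl gives the chloroalkyne, lithium–chlorine exchange with a second equivalent gives the lithium acetylide and water protonates it (the dichlorovinyl ether route to ynol ethers), at temperatures where neither the benzyl ether nor the ring C–H is metalated.

Step 7
Reactants: 11 2-(benzyloxy)-1-(ethynyloxy)-3,4,5-trimethoxybenzene
Product: 12 3-[2-(benzyloxy)-3,4,5-trimethoxyphenoxy]-4-methoxycyclobut-2-en-1-one (racemic)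
Conditions: MeOCH2COCl (slow addition), Et3N, CH2Cl2, 0 °C → rt
Reagents that add atoms: methoxyacetyl chloride, COCC(Cl)=O
Why: Methoxyketene, released by dehydrochlorination of the acid chloride, undergoes the ketene–ynol ether (2+2) cycloaddition with its carbonyl carbon bonding to the nucleophilic terminal alkyne carbon, which gives the 3-aryloxy-4-methoxycyclobutenone as a racemate whose single stereocentre is erased in step 10.

Step 8
Reactants: 13 2,4,6-trimethoxyphenol
Product: 14 2-{[(E)-1,2-dichloroethenyl]oxy}-1,3,5-trimethoxybenzene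
Conditions: Cl2C=CHCl, K2CO3, DMF, 70 °C
Reagents that add atoms: trichloroethylene, ClC=C(Cl)Cl
Why: The same anti addition of a phenoxide to dichloroacetylene generated in the flask applies, and a phenoxide with two ortho methoxy groups still adds to the unhindered alkyne.

Step 9
Reactants: 14 2-{[(E)-1,2-dichloroethenyl]oxy}-1,3,5-trimethoxybenzene
Product: 17 2-(ethynyloxy)-1,3,5-trimethoxybenzene, via chloroethynyl ether 15 (not isolated), via lithium acetylide 16 (not isolated)
Conditions: n-BuLi (2.5 equiv), THF, −78 → −40 °C; then H2O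
Reagents that add atoms: none
Why: The same elimination, lithium–chlorine exchange and protonation sequence gives the terminal ynol ether, which the two ortho methoxy groups shield against oligomerisation.

Step 10
Reactants: 12 3-[2-(benzyloxy)-3,4,5-trimethoxyphenoxy]-4-methoxycyclobut-2-en-1-one; 17 2-(ethynyloxy)-1,3,5-trimethoxybenzene
Product: 22 3-[2-(benzyloxy)-3,4,5-trimethoxyphenoxy]-2-methoxy-5-(2,4,6-trimethoxyphenoxy)phenol, via vinylketene 18 (not isolated), via vinylcyclobutenone 19 (not isolated), via dienylketene 20 (not isolated), via cyclohexadienone 21 (not isolated)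
Conditions: 17 (1.5 equiv), PhMe, 80 → 110 °C, sealed tube, argon
Reagents that add atoms: none
Why: Heating opens 12 by four-electron conrotatory cleavage of its C1–C4 bond (methoxy turning outward) to the aryloxy-substituted vinylketene 18, whose ketene C=C bond adds ynol ether 17 in a (2+2) cycloaddition to give the 4-vinylcyclobutenone 19. A second, reversible four-electron ring opening gives dienylketene 20, and ring B then closes by thermal six-electron disrotatory electrocyclisation between the ketene carbon and the methoxy-bearing terminus (B3–B4), after which cyclohexadienone 21 enolises to phenol 22. The closest known reaction type is the Danheiser benzannulation of cyclobutenones with alkoxy- and siloxyacetylenes, here with an oxygen donor on each partner. The sp3 carbon of 21 and the alkene geometries of 18 to 20 are transient, so no stereocentre remains. The one selectivity needed is the orientation of the ketene–alkyne cycloaddition: the ether oxygen makes the terminal carbon of 17 nucleophilic, so it bonds to the ketene carbonyl carbon (B2–B3) and the oxygen-bearing carbon bonds to the ketene α-carbon (B1–B6), which puts the ring A oxygen on B1, meta to the new hydroxyl and to the ring C oxygen. Aromatisation needs a hydrogen on the methoxy-bearing carbon, which the monosubstituted C4 of 12 supplies.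

Step 11
Reactants: 22 3-[2-(benzyloxy)-3,4,5-trimethoxyphenoxy]-2-methoxy-5-(2,4,6-trimethoxyphenoxy)phenol
Product: 23 1-[2-(benzyloxy)-3,4,5-trimethoxyphenoxy]-2,3-dimethoxy-5-(2,4,6-trimethoxyphenoxy)benzene
Conditions: MeI, K2CO3, acetone, reflux
Reagents that add atoms: iodomethane, CI
Why: Williamson methylation caps the only free hydroxyl (B3) so that the next phenol to be freed is the only nucleophile in the arylation.

Step 12
Reactants: 23 1-[2-(benzyloxy)-3,4,5-trimethoxyphenoxy]-2,3-dimethoxy-5-(2,4,6-trimethoxyphenoxy)benzene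
Product: 24 6-[2,3-dimethoxy-5-(2,4,6-trimethoxyphenoxy)phenoxy]-2,3,4-trimethoxyphenol
Conditions: H2 (1 atm), 10% Pd/C, EtOAc–MeOH, rt
Reagents that add atoms: none
Why: Catalytic hydrogenolysis cleaves the benzylic C–O bond only, since diaryl and aryl methyl ethers are inert under these conditions, and frees the hydroxyl on C2 of ring C.

Step 13
Reactants: 25 4-bromo-2,6-dimethoxyphenol; 26 3,4,5-trimethoxyphenylboronic acid
Product: 27 5-bromo-1,3-dimethoxy-2-(3,4,5-trimethoxyphenoxy)benzene
Conditions: Cu(OAc)2, pyridine, 4 Å MS, CH2Cl2, air, rt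
Reagents that add atoms: none
Why: The Chan–Lam oxidative coupling of an arylboronic acid with a phenol runs at room temperature, tolerates two ortho substituents on the phenol and leaves the aryl bromide needed in step 14 untouched.

Step 14
Reactants: 24 6-[2,3-dimethoxy-5-(2,4,6-trimethoxyphenoxy)phenoxy]-2,3,4-trimethoxyphenol; 27 5-bromo-1,3-dimethoxy-2-(3,4,5-trimethoxyphenoxy)benzene
Product: 28 2-(3-{2-[3,5-dimethoxy-4-(3,4,5-trimethoxyphenoxy)phenoxy]-3,4,5-trimethoxyphenoxy}-4,5-dimethoxyphenoxy)-1,3,5-trimethoxybenzene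
Conditions: CuI (cat.), picolinic acid (cat.), K3PO4, DMSO, 90 °C
Reagents that add atoms: none
Why: Ullmann-type copper-catalysed O-arylation with a picolinic acid ligand accepts phenols with two ortho substituents, and the bromide of 27 has both ortho positions free.

Step 15
Reactants: 28 2-(3-{2-[3,5-dimethoxy-4-(3,4,5-trimethoxyphenoxy)phenoxy]-3,4,5-trimethoxyphenoxy}-4,5-dimethoxyphenoxy)-1,3,5-trimethoxybenzene
Product: 29 2-(3-{2-[3,5-dihydroxy-4-(3,4,5-trihydroxyphenoxy)phenoxy]-3,4,5-trihydroxyphenoxy}-4,5-dihydroxyphenoxy)benzene-1,3,5-triol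
Conditions: BBr3 (excess), CH2Cl2, −78 °C → rt, argon; then degassed H2O
Reagents that add atoms: none
Why: BBr3 cleaves all thirteen aryl methyl ethers by Lewis acid complexation and bromide attack at the methyl carbon (Lewis acid ether cleavage), while the four diaryl ether bonds offer no sp3 carbon for attack and should stay intact.

**Compound list**

1 | 2,3,4-trimethoxybenzaldehyde | O=Cc1ccc(OC)c(OC)c1OC | starting material
2 | 2,3,4-trimethoxyphenyl formate (not isolated) | O=COc1ccc(OC)c(OC)c1OC | intermediate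
3 | 2,3,4-trimethoxyphenol | Oc1ccc(OC)c(OC)c1OC | intermediate
4 | 2-hydroxy-3,4,5-trimethoxybenzaldehyde | O=Cc1cc(OC)c(OC)c(OC)c1O | intermediate
5 | 2-(benzyloxy)-3,4,5-trimethoxybenzaldehyde | O=Cc1cc(OC)c(OC)c(OC)c1OCc1ccccc1 | intermediate
6 | 2-(benzyloxy)-3,4,5-trimethoxyphenyl formate (not isolated) | O=COc1cc(OC)c(OC)c(OC)c1OCc1ccccc1 | intermediate
7 | 2-(benzyloxy)-3,4,5-trimethoxyphenol | Oc1cc(OC)c(OC)c(OC)c1OCc1ccccc1 | intermediate
8 | 2-(benzyloxy)-1-{[(E)-1,2-dichloroethenyl]oxy}-3,4,5-trimethoxybenzene | Cl/C=C(/Cl)Oc1cc(OC)c(OC)c(OC)c1OCc1ccccc1 | intermediate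
9 | 2-(benzyloxy)-1-[(chloroethynyl)oxy]-3,4,5-trimethoxybenzene (not isolated) | ClC#COc1cc(OC)c(OC)c(OC)c1OCc1ccccc1 | intermediate
10 | lithium 2-[2-(benzyloxy)-3,4,5-trimethoxyphenoxy]ethynide (not isolated) | [Li]C#COc1cc(OC)c(OC)c(OC)c1OCc1ccccc1 | intermediate
11 | 2-(benzyloxy)-1-(ethynyloxy)-3,4,5-trimethoxybenzene | C#COc1cc(OC)c(OC)c(OC)c1OCc1ccccc1 | intermediate
12 | 3-[2-(benzyloxy)-3,4,5-trimethoxyphenoxy]-4-methoxycyclobut-2-en-1-one (racemic) | COC1C(=O)C=C1Oc1cc(OC)c(OC)c(OC)c1OCc1ccccc1 | intermediate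
13 | 2,4,6-trimethoxyphenol | COc1cc(OC)c(O)c(OC)c1 | starting material
14 | 2-{[(E)-1,2-dichloroethenyl]oxy}-1,3,5-trimethoxybenzene | Cl/C=C(/Cl)Oc1c(OC)cc(OC)cc1OC | intermediate
15 | 2-[(chloroethynyl)oxy]-1,3,5-trimethoxybenzene (not isolated) | ClC#COc1c(OC)cc(OC)cc1OC | intermediate
16 | lithium 2-(2,4,6-trimethoxyphenoxy)ethynide (not isolated) | [Li]C#COc1c(OC)cc(OC)cc1OC | intermediate
17 | 2-(ethynyloxy)-1,3,5-trimethoxybenzene | C#COc1c(OC)cc(OC)cc1OC | intermediate
18 | (3Z)-3-[2-(benzyloxy)-3,4,5-trimethoxyphenoxy]-4-methoxybuta-1,3-dien-1-one (vinylketene, not isolated) | O=C=C/C(Oc1cc(OC)c(OC)c(OC)c1OCc1ccccc1)=C/OC | intermediate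
19 | 4-{(Z)-1-[2-(benzyloxy)-3,4,5-trimethoxyphenoxy]-2-methoxyethenyl}-3-(2,4,6-trimethoxyphenoxy)cyclobut-2-en-1-one (racemic, not isolated) | O=C1C=C(Oc2c(OC)cc(OC)cc2OC)C1/C(Oc1cc(OC)c(OC)c(OC)c1OCc1ccccc1)=C/OC | intermediate
20 | (3E,5Z)-5-[2-(benzyloxy)-3,4,5-trimethoxyphenoxy]-6-methoxy-3-(2,4,6-trimethoxyphenoxy)hexa-1,3,5-trien-1-one (dienylketene, not isolated) | O=C=C/C(Oc1c(OC)cc(OC)cc1OC)=C\C(Oc1cc(OC)c(OC)c(OC)c1OCc1ccccc1)=C\OC | intermediate
21 | 5-[2-(benzyloxy)-3,4,5-trimethoxyphenoxy]-6-methoxy-3-(2,4,6-trimethoxyphenoxy)cyclohexa-2,4-dien-1-one (racemic, not isolated) | O=C1C=C(Oc2c(OC)cc(OC)cc2OC)C=C(Oc2cc(OC)c(OC)c(OC)c2OCc2ccccc2)C1OC | intermediate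
22 | 3-[2-(benzyloxy)-3,4,5-trimethoxyphenoxy]-2-methoxy-5-(2,4,6-trimethoxyphenoxy)phenol | Oc1cc(Oc2c(OC)cc(OC)cc2OC)cc(Oc2cc(OC)c(OC)c(OC)c2OCc2ccccc2)c1OC | intermediate
23 | 1-[2-(benzyloxy)-3,4,5-trimethoxyphenoxy]-2,3-dimethoxy-5-(2,4,6-trimethoxyphenoxy)benzene | COc1cc(Oc2c(OC)cc(OC)cc2OC)cc(Oc2cc(OC)c(OC)c(OC)c2OCc2ccccc2)c1OC | intermediate
24 | 6-[2,3-dimethoxy-5-(2,4,6-trimethoxyphenoxy)phenoxy]-2,3,4-trimethoxyphenol | COc1cc(Oc2c(OC)cc(OC)cc2OC)cc(Oc2cc(OC)c(OC)c(OC)c2O)c1OC | intermediate
25 | 4-bromo-2,6-dimethoxyphenol | COc1cc(Br)cc(OC)c1O | starting material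
26 | 3,4,5-trimethoxyphenylboronic acid | COc1cc(B(O)O)cc(OC)c1OC | starting material
27 | 5-bromo-1,3-dimethoxy-2-(3,4,5-trimethoxyphenoxy)benzene | COc1cc(Br)cc(OC)c1Oc1cc(OC)c(OC)c(OC)c1 | intermediate
28 | 2-(3-{2-[3,5-dimethoxy-4-(3,4,5-trimethoxyphenoxy)phenoxy]-3,4,5-trimethoxyphenoxy}-4,5-dimethoxyphenoxy)-1,3,5-trimethoxybenzene | COc1cc(OC)c(Oc2cc(OC)c(OC)c(Oc3cc(OC)c(OC)c(OC)c3Oc3cc(OC)c(Oc4cc(OC)c(OC)c(OC)c4)c(OC)c3)c2)c(OC)c1 | intermediate
29 | 2-(3-{2-[3,5-dihydroxy-4-(3,4,5-trihydroxyphenoxy)phenoxy]-3,4,5-trihydroxyphenoxy}-4,5-dihydroxyphenoxy)benzene-1,3,5-triol (CNP0228612.0) | Oc1cc(O)c(Oc2cc(O)c(O)c(Oc3cc(O)c(O)c(O)c3Oc3cc(O)c(Oc4cc(O)c(O)c(O)c4)c(O)c3)c2)c(O)c1 | target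

**Totals**

Total step count: 15.
Longest linear sequence: 12 steps (steps 1–7, 10, 11, 12, 14, 15).

**Steps most likely to fail**

Step 10. The vinylogous-ester cyclobutenone may open too slowly, so that the ynol ether oligomerises first, or the vinylketene may dimerise or acylate the phenol as it forms instead of adding to the alkyne. Fallback (ring B purchased, both ether bonds made by copper coupling), from 7 to 23: Ullmann coupling of phenol 7 with commercial 3-bromo-4,5-dimethoxybenzaldehyde (CuI, N,N-dimethylglycine, Cs2CO3, dioxane, 100 °C) should give 3-[2-(benzyloxy)-3,4,5-trimethoxyphenoxy]-4,5-dimethoxybenzaldehyde F1. Baeyer–Villiger oxidation with mCPBA then gives 3-[2-(benzyloxy)-3,4,5-trimethoxyphenoxy]-4,5-dimethoxyphenyl formate F2, and methanolysis gives 3-[2-(benzyloxy)-3,4,5-trimethoxyphenoxy]-4,5-dimethoxyphenol F3. A second Ullmann coupling of F3 with commercial 2-iodo-1,3,5-trimethoxybenzene gives 23 directly, and the route continues with step 12.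

Step 7. Methoxyketene may dimerise or oligomerise faster than it adds to the less nucleophilic aryl ynol ether, and the aryloxy group of the vinylogous ester may be lost by hydrolysis during isolation. Fallback (the same vinylketene generated by Wolff rearrangement instead of cyclobutenone opening), from 7 to 22:
- O-alkylation of phenol 7 with methyl bromoacetate (K2CO3, acetone) should give methyl [2-(benzyloxy)-3,4,5-trimethoxyphenoxy]acetate F4.
- Claisen formylation (HCO2Me, NaH, THF) gives methyl 2-[2-(benzyloxy)-3,4,5-trimethoxyphenoxy]-3-oxopropanoate F5.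
- O-methylation of its enolate (Me2SO4, K2CO3, DMF) gives methyl (2Z)-2-[2-(benzyloxy)-3,4,5-trimethoxyphenoxy]-3-methoxyprop-2-enoate F6, expected with the methoxy group trans to the ester.
- Saponification (LiOH, THF–H2O) gives (2Z)-2-[2-(benzyloxy)-3,4,5-trimethoxyphenoxy]-3-methoxyprop-2-enoic acid F7.
- Oxalyl chloride with catalytic DMF gives (2Z)-2-[2-(benzyloxy)-3,4,5-trimethoxyphenoxy]-3-methoxyprop-2-enoyl chloride F8.
- Acylation of diazomethane (CH2N2, Et3N, Et2O, 0 °C, as in the first stage of an Arndt–Eistert sequence) gives (3Z)-3-[2-(benzyloxy)-3,4,5-trimethoxyphenoxy]-1-diazo-4-methoxybut-3-en-2-one F9; the electron-rich push–pull alkene should resist dipolar addition of diazomethane.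
- Irradiation of F9 with ynol ether 17 (ClCH2CH2Cl, 300 nm, then 80 °C) triggers the Wolff rearrangement to vinylketene 18, which follows the same path through 19, 20 and 21 to phenol 22, where the route is rejoined.

Step 14. The phenoxide of 24, flanked by an aryloxy and a methoxy group, may bind copper poorly and couple slowly, so that hydrodebromination of the electron-rich bromide 27 takes over. Fallback (oxidative coupling with a boron partner instead of a halide), from 27 to 28: bromine–lithium exchange on 27 (n-BuLi, THF, −78 °C), trapping with B(OiPr)3 and aqueous HCl should give [3,5-dimethoxy-4-(3,4,5-trimethoxyphenoxy)phenyl]boronic acid F10. Chan–Lam coupling of F10 with phenol 24 (Cu(OAc)2, pyridine, 4 Å MS, CH2Cl2, air, rt) then gives 28.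

**Further compounds**

F1 | step 10 | 3-[2-(benzyloxy)-3,4,5-trimethoxyphenoxy]-4,5-dimethoxybenzaldehyde | O=Cc1cc(OC)c(OC)c(Oc2cc(OC)c(OC)c(OC)c2OCc2ccccc2)c1
F2 | step 10 | 3-[2-(benzyloxy)-3,4,5-trimethoxyphenoxy]-4,5-dimethoxyphenyl formate | O=COc1cc(OC)c(OC)c(Oc2cc(OC)c(OC)c(OC)c2OCc2ccccc2)c1
F3 | step 10 | 3-[2-(benzyloxy)-3,4,5-trimethoxyphenoxy]-4,5-dimethoxyphenol | Oc1cc(OC)c(OC)c(Oc2cc(OC)c(OC)c(OC)c2OCc2ccccc2)c1
F4 | step 7 | methyl [2-(benzyloxy)-3,4,5-trimethoxyphenoxy]acetate | COC(=O)COc1cc(OC)c(OC)c(OC)c1OCc1ccccc1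
F5 | step 7 | methyl 2-[2-(benzyloxy)-3,4,5-trimethoxyphenoxy]-3-oxopropanoate (racemic, enolised in the flask) | COC(=O)C(C=O)Oc1cc(OC)c(OC)c(OC)c1OCc1ccccc1
F6 | step 7 | methyl (2Z)-2-[2-(benzyloxy)-3,4,5-trimethoxyphenoxy]-3-methoxyprop-2-enoate | COC(=O)/C(Oc1cc(OC)c(OC)c(OC)c1OCc1ccccc1)=C/OC
F7 | step 7 | (2Z)-2-[2-(benzyloxy)-3,4,5-trimethoxyphenoxy]-3-methoxyprop-2-enoic acid | OC(=O)/C(Oc1cc(OC)c(OC)c(OC)c1OCc1ccccc1)=C/OC
F8 | step 7 | (2Z)-2-[2-(benzyloxy)-3,4,5-trimethoxyphenoxy]-3-methoxyprop-2-enoyl chloride | ClC(=O)/C(Oc1cc(OC)c(OC)c(OC)c1OCc1ccccc1)=C/OC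
F9 | step 7 | (3Z)-3-[2-(benzyloxy)-3,4,5-trimethoxyphenoxy]-1-diazo-4-methoxybut-3-en-2-one | [N-]=[N+]=CC(=O)/C(Oc1cc(OC)c(OC)c(OC)c1OCc1ccccc1)=C/OC
F10 | step 14 | [3,5-dimethoxy-4-(3,4,5-trimethoxyphenoxy)phenyl]boronic acid | COc1cc(B(O)O)cc(OC)c1Oc1cc(OC)c(OC)c(OC)c1
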